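## Retrosynthetic overview

1. Target ⇒ seco-diterpenoid diketo acid 17 + (S)-glycidol (ester C–O by epoxide opening), with the 2-O-acetyl group placed last through a cyclic orthoacetate.
2. 17 ⇒ methyl ketone 10 + methyl (E)-4-bromo-3-methylbut-2-enoate: enolate allylation, then Wacker oxidation (C=O of the oxobutyl arm) and asymmetric hydrogenation (side-chain methyl stereocentre).
3. 10 ⇒ acyclic dienol 9 in one cationic cascade: olefin protonation, 6-endo C–C ring closure, 1,2-methyl shift (semipinacol). This forms the only ring and both ring stereocentres.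
4. 9 ⇒ alkynol 4 + homoprenyl Grignard (anti-carbomagnesiation fixes the E geometry); 4 ⇒ hex-5-en-1-yne + acetone.

Assumption: descriptors (ring 1R,2R; chain 3R; glycerol 2S) are derived from the given SMILES, and hex-5-en-1-yne, 5-bromo-2-methylpent-2-ene and (S)-glycidol are taken as catalogue chemicals.

## Route

Step 1
Reactants: 1 hex-5-en-1-yne; 2 acetone
Product: 4 2-methyloct-7-en-3-yn-2-ol, via lithium hex-5-en-1-yn-1-ide 3 (not isolated)
Conditions: n-BuLi, THF, −78 °C; then 2, −78 → 0 °C; H2O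
Reagents that add atoms: none
Why: Acetylide addition to a ketone; only the terminal alkyne C–H is acidic enough for n-BuLi and no stereocentre is formed.

Step 2
Reactants: 4 2-methyloct-7-en-3-yn-2-ol; 5 5-bromo-2-methylpent-2-ene
Product: 9 (3E)-2-methyl-3-(4-methylpent-3-en-1-yl)octa-3,7-dien-2-ol, via (4-methylpent-3-en-1-yl)magnesium bromide 6 (not isolated), via bromomagnesium 2-methyloct-7-en-3-yn-2-olate 7 (not isolated), via cyclic alkenylmagnesium alkoxide 8 (not isolated)
Conditions: 5, Mg, THF, rt (gives 6, 2.5 equiv); 4, CuI (10 mol%), THF, 0 → 65 °C; H2O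
Reagents that add atoms: none
Why: Copper-catalysed anti-carbomagnesiation of a propargylic alkoxide; the alkyl group adds to the alkyne carbon next to the carbinol and magnesium ends on the distal carbon in a five-membered O–Mg–C chelate, so protonolysis gives only the E-olefin (carbinol trans to the butenyl chain).

Step 3
Reactants: 9 (3E)-2-methyl-3-(4-methylpent-3-en-1-yl)octa-3,7-dien-2-ol
Product: 10 1-[(1R,2R)-2-(but-3-en-1-yl)-1,3,3-trimethylcyclohexyl]ethan-1-one
Conditions: (S,S)-IDPi chiral Brønsted acid (5 mol%), (CF3)3COH/CHCl3 1:3, −40 °C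
Reagents that add atoms: none
Why: Proposed new method: a confined chiral imidodiphosphorimidate acid protonates the electron-rich 4-methylpent-3-enyl olefin, the tertiary cation is captured 6-endo by the CH terminus of the E-allylic double bond (anti addition, so acetyl and butenyl end up trans), and the resulting β-hydroxy cation collapses by a 1,2-methyl shift from the carbinol carbon (semipinacol) with loss of the O–H proton that turns the catalyst over, while the ion-paired chiral anion sets the absolute sense (1R,2R; the catalyst antipode must be assigned by experiment); the two carbinol methyls are identical so only one ketone can form and the monosubstituted alkene is far too electron-poor to compete; closest known reactions are chiral-acid-catalysed enantioselective polyene cyclisations, acid-catalysed semipinacol rearrangements of allylic alcohols and the pinacol-terminated Prins cyclisation.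

Step 4
Reactants: 11 methyl 3-methylbut-2-enoate
Product: 12 methyl (2E)-4-bromo-3-methylbut-2-enoate
Conditions: NBS, AIBN (cat.), PhCF3, reflux; then 130 °C and distillation (Z isomer lost as butenolide)
Reagents that add atoms: N-bromosuccinimide O=C1CCC(=O)N1Br
Why: Wohl–Ziegler allylic bromination; the unwanted Z-bromo ester lactonises on heating and is removed, leaving the geometrically pure E isomer needed for the later hydrogenation.

Step 5
Reactants: 10 1-[(1R,2R)-2-(but-3-en-1-yl)-1,3,3-trimethylcyclohexyl]ethan-1-one; 12 methyl (2E)-4-bromo-3-methylbut-2-enoate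
Product: 14 methyl (2E)-6-[(1R,2R)-2-(but-3-en-1-yl)-1,3,3-trimethylcyclohexyl]-3-methyl-6-oxohex-2-enoate, via lithium enolate 13 (not isolated)
Conditions: LDA, THF, −78 °C; then 12, DMPU, −78 → −20 °C
Reagents that add atoms: none
Why: Ketone enolate SN2 allylation; the only enolisable position is the acetyl methyl (the other α-carbon is quaternary), β,β-disubstitution of the enoate blocks Michael and cyclopropanation pathways, and the olefin geometry is retained.

Step 6
Reactants: 14 methyl (2E)-6-[(1R,2R)-2-(but-3-en-1-yl)-1,3,3-trimethylcyclohexyl]-3-methyl-6-oxohex-2-enoate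
Product: 15 (2E)-6-[(1R,2R)-2-(but-3-en-1-yl)-1,3,3-trimethylcyclohexyl]-3-methyl-6-oxohex-2-enoic acid
Conditions: LiOH, THF/MeOH/H2O, rt; then 1 M HCl
Reagents that add atoms: lithium hydroxide [Li+].[OH-]
Why: Saponification, done before the 1,6-diketone exists so that base cannot trigger an intramolecular aldol; the hindered ketone and both stereocentres (neither α to a carbonyl with an H) are inert.

Step 7
Reactants: 15 (2E)-6-[(1R,2R)-2-(but-3-en-1-yl)-1,3,3-trimethylcyclohexyl]-3-methyl-6-oxohex-2-enoic acid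
Product: 16 (2E)-3-methyl-6-oxo-6-[(1R,2R)-1,3,3-trimethyl-2-(3-oxobutyl)cyclohexyl]hex-2-enoic acid
Conditions: PdCl2 (10 mol%), CuCl (re-oxidised by O2), O2 (1 atm), DMF/H2O 7:1, rt
Reagents that add atoms: water O
Why: Tsuji–Wacker oxidation; Markovnikov hydroxypalladation turns only the monosubstituted alkene into the methyl ketone, the conjugated trisubstituted olefin being unreactive.

Step 8
Reactants: 16 (2E)-3-methyl-6-oxo-6-[(1R,2R)-1,3,3-trimethyl-2-(3-oxobutyl)cyclohexyl]hex-2-enoic acid
Product: 17 (3R)-3-methyl-6-oxo-6-[(1R,2R)-1,3,3-trimethyl-2-(3-oxobutyl)cyclohexyl]hexanoic acid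
Conditions: H2 (100 atm), Ru(OAc)2[(S)-BINAP] (1 mol%), MeOH, 25 °C
Reagents that add atoms: none
Why: Carboxylate-directed Ru–BINAP asymmetric hydrogenation of an (E)-3-methylalk-2-enoic acid (the geranic acid → citronellic acid manifold) sets the 3R centre by catalyst control; the BINAP antipode is the one that gives (R)-citronellic acid from geranic acid (to be confirmed on that model), and unfunctionalised ketones are not reduced by this catalyst.

Step 9
Reactants: 17 (3R)-3-methyl-6-oxo-6-[(1R,2R)-1,3,3-trimethyl-2-(3-oxobutyl)cyclohexyl]hexanoic acid; 18 (S)-glycidol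
Product: 19 (2S)-2,3-dihydroxypropyl (3R)-3-methyl-6-oxo-6-[(1R,2R)-1,3,3-trimethyl-2-(3-oxobutyl)cyclohexyl]hexanoate
Conditions: Ti(OiPr)4 (1.2 equiv), CH2Cl2, rt; aq tartaric acid work-up
Reagents that add atoms: none
Why: Titanium-templated opening of a 2,3-epoxy alcohol by a carboxylic acid at the unsubstituted C-3; the epoxide stereocentre is not touched, so (S)-glycidol gives the sn-1 ester with 2S configuration.

Step 10
Reactants: 19 (2S)-2,3-dihydroxypropyl (3R)-3-methyl-6-oxo-6-[(1R,2R)-1,3,3-trimethyl-2-(3-oxobutyl)cyclohexyl]hexanoate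
Product: 21 (2S)-2-acetoxy-3-hydroxypropyl (3R)-3-methyl-6-oxo-6-[(1R,2R)-1,3,3-trimethyl-2-(3-oxobutyl)cyclohexyl]hexanoate (CNP0287223.1), via cyclic orthoacetate 20 (not isolated)
Conditions: MeC(OMe)3, PPTS (cat.), CH2Cl2, rt; then AcOH/H2O 4:1, 0 °C; cold, fast purification on boric-acid-treated silica
Reagents that add atoms: trimethyl orthoacetate COC(C)(OC)OC; water O
Why: Regioselective monoacylation of a 1,2-diol through its cyclic orthoester; kinetic acid hydrolysis expels the primary oxygen and leaves the acetate on the secondary oxygen, with no bond to the stereocentre broken.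

## Compound list

1 | hex-5-en-1-yne | C#CCCC=C | starting material
2 | acetone | CC(C)=O | starting material
3 | lithium hex-5-en-1-yn-1-ide | [Li]C#CCCC=C | intermediate
4 | 2-methyloct-7-en-3-yn-2-ol | CC(C)(O)C#CCCC=C | intermediate
5 | 5-bromo-2-methylpent-2-ene | CC(C)=CCCBr | starting material
6 | (4-methylpent-3-en-1-yl)magnesium bromide | CC(C)=CCC[Mg]Br | intermediate
7 | bromomagnesium 2-methyloct-7-en-3-yn-2-olate | CC(C)(O[Mg]Br)C#CCCC=C | intermediate
8 | 3-(but-3-en-1-yl)-5,5-dimethyl-4-(4-methylpent-3-en-1-yl)-2,5-dihydro-1,2-oxamagnesole (cyclic alkenylmagnesium alkoxide) | C=CCCC1=C(CCC=C(C)C)C(C)(C)O[Mg]1 | intermediate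
9 | (3E)-2-methyl-3-(4-methylpent-3-en-1-yl)octa-3,7-dien-2-ol | CC(C)(O)/C(CCC=C(C)C)=C/CCC=C | intermediate
10 | 1-[(1R,2R)-2-(but-3-en-1-yl)-1,3,3-trimethylcyclohexyl]ethan-1-one | C=CCC[C@@H]1C(C)(C)CCC[C@@]1(C)C(C)=O | intermediate
11 | methyl 3-methylbut-2-enoate | COC(=O)C=C(C)C | starting material
12 | methyl (2E)-4-bromo-3-methylbut-2-enoate | COC(=O)/C=C(C)/CBr | intermediate
13 | lithium 1-[(1R,2R)-2-(but-3-en-1-yl)-1,3,3-trimethylcyclohexyl]ethen-1-olate | C=CCC[C@@H]1C(C)(C)CCC[C@@]1(C)C(=C)O[Li] | intermediate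
14 | methyl (2E)-6-[(1R,2R)-2-(but-3-en-1-yl)-1,3,3-trimethylcyclohexyl]-3-methyl-6-oxohex-2-enoate | C=CCC[C@@H]1C(C)(C)CCC[C@@]1(C)C(=O)CC/C(C)=C/C(=O)OC | intermediate
15 | (2E)-6-[(1R,2R)-2-(but-3-en-1-yl)-1,3,3-trimethylcyclohexyl]-3-methyl-6-oxohex-2-enoic acid | C=CCC[C@@H]1C(C)(C)CCC[C@@]1(C)C(=O)CC/C(C)=C/C(=O)O | intermediate
16 | (2E)-3-methyl-6-oxo-6-[(1R,2R)-1,3,3-trimethyl-2-(3-oxobutyl)cyclohexyl]hex-2-enoic acid | CC(=O)CC[C@@H]1C(C)(C)CCC[C@@]1(C)C(=O)CC/C(C)=C/C(=O)O | intermediate
17 | (3R)-3-methyl-6-oxo-6-[(1R,2R)-1,3,3-trimethyl-2-(3-oxobutyl)cyclohexyl]hexanoic acid | CC(=O)CC[C@@H]1C(C)(C)CCC[C@@]1(C)C(=O)CC[C@@H](C)CC(=O)O | intermediate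
18 | (S)-glycidol [(2S)-oxiran-2-ylmethanol] | OC[C@H]1CO1 | starting material
19 | (2S)-2,3-dihydroxypropyl (3R)-3-methyl-6-oxo-6-[(1R,2R)-1,3,3-trimethyl-2-(3-oxobutyl)cyclohexyl]hexanoate | CC(=O)CC[C@@H]1C(C)(C)CCC[C@@]1(C)C(=O)CC[C@@H](C)CC(=O)OC[C@H](CO)O | intermediate
20 | cyclic orthoacetate of 19: (2-methoxy-2-methyl-1,3-dioxolan-4-yl)methyl ester, glycerol carbon as in 19, both epimers at the orthoester carbon | CC(=O)CC[C@@H]1C(C)(C)CCC[C@@]1(C)C(=O)CC[C@@H](C)CC(=O)OC[C@@H]2COC(C)(OC)O2 | intermediate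
21 | (2S)-2-acetoxy-3-hydroxypropyl (3R)-3-methyl-6-oxo-6-[(1R,2R)-1,3,3-trimethyl-2-(3-oxobutyl)cyclohexyl]hexanoate | CC(=O)CC[C@@H]1C(C)(C)CCC[C@@]1(C)C(=O)CC[C@@H](C)CC(=O)OC[C@H](CO)OC(C)=O | target

## Step count

Total steps: 10. Longest linear sequence: 9 (steps 1, 2, 3, 5, 6, 7, 8, 9, 10; step 4 is a one-step side branch).

## Three steps most likely to fail, with fallbacks

**Step 2 (anti-carbomagnesiation of a tertiary propargylic alkoxide with an alkyl Grignard).** The addition next to a fully substituted carbinol may be slow or incomplete. The fallback sets out from 4 and comes back at 9, building the same E-olefin by hydroxyl-directed trans-hydrometalation and cross-coupling. Ruthenium-catalysed trans-hydrostannation of 4 (Bu3SnH, [Cp*RuCl]4, CH2Cl2) places tin on the carbon next to the carbinol and gives (3Z)-2-methyl-3-(tributylstannyl)octa-3,7-dien-2-ol F1. Iododestannylation (I2, CH2Cl2, 0 °C) gives (3Z)-3-iodo-2-methylocta-3,7-dien-2-ol F2 with retention. Negishi coupling of F2 with the homoprenylzinc reagent made from 5 (Mg then ZnCl2; Pd(dppf)Cl2, THF, 50 °C) returns 9 with the required geometry.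

**Step 3 (the proposed asymmetric proto-cyclisation/semipinacol cascade).** The main risks are ionisation of the tertiary allylic alcohol by the acid and insufficient enantioselectivity. The fallback sets out from 9 and comes back at 10. It takes the absolute configuration from a reagent-controlled epoxidation and runs the ring closure under Lewis-acid conditions in which the carbinol is held as an aluminium alkoxide.
- Shi epoxidation (L-fructose-derived ketone, Oxone, buffered MeCN/dimethoxymethane, 0 °C) of the more accessible 4-methylpent-3-enyl olefin gives (3E)-3-{2-[(2S)-3,3-dimethyloxiran-2-yl]ethyl}-2-methylocta-3,7-dien-2-ol F3.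
- MeAlCl2 (2.2 equiv, CH2Cl2, −78 °C) triggers the epoxy-olefin cyclisation, terminated by the same pinacol-type methyl shift, to give 1-[(1R,2R,4S)-2-(but-3-en-1-yl)-4-hydroxy-1,3,3-trimethylcyclohexyl]ethan-1-one F4. This still relies on the methyl-shift termination, so it answers the ionisation and enantioselectivity risks but not a failure of the shift itself.
- 1,1'-Thiocarbonyldiimidazole (DMAP, ClCH2CH2Cl, 60 °C) converts F4 into O-[(1S,3R,4R)-4-acetyl-3-(but-3-en-1-yl)-2,2,4-trimethylcyclohexyl] 1H-imidazole-1-carbothioate F5.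
- Barton–McCombie reduction (Bu3SnH 0.5 M, AIBN, toluene, 100 °C; high hydride concentration to outrun 5-exo closure onto the butenyl group) returns 10.

**Step 10 (orthoester-based 2-O-acetylation).** The risks are imperfect regioselectivity and 2→3 acetyl migration. The fallback sets out from 17 and 18 and comes back at 21, using a protecting group that is removed under neutral conditions.
- 18 is converted (NaH, 4-methoxybenzyl chloride, Bu4NI, THF) into (2R)-2-{[(4-methoxyphenyl)methoxy]methyl}oxirane F6.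
- Acid 17 opens F6 at the terminal carbon ((salen)Co(III) carboxylate catalyst, iPr2NEt, TBME, rt) to give (2S)-2-hydroxy-3-[(4-methoxyphenyl)methoxy]propyl (3R)-3-methyl-6-oxo-6-[(1R,2R)-1,3,3-trimethyl-2-(3-oxobutyl)cyclohexyl]hexanoate F7.
- Acetylation (Ac2O, pyridine, DMAP, 0 °C) gives (2S)-2-acetoxy-3-[(4-methoxyphenyl)methoxy]propyl (3R)-3-methyl-6-oxo-6-[(1R,2R)-1,3,3-trimethyl-2-(3-oxobutyl)cyclohexyl]hexanoate F8.
- DDQ (CH2Cl2/pH 7 buffer, 0 °C) removes the PMB group and returns 21.

## Further compounds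

F1 | step 2 | (3Z)-2-methyl-3-(tributylstannyl)octa-3,7-dien-2-ol | CC(C)(O)/C(=C/CCC=C)[Sn](CCCC)(CCCC)CCCC
F2 | step 2 | (3Z)-3-iodo-2-methylocta-3,7-dien-2-ol | CC(C)(O)/C(I)=C/CCC=C
F3 | step 3 | (3E)-3-{2-[(2S)-3,3-dimethyloxiran-2-yl]ethyl}-2-methylocta-3,7-dien-2-ol | CC(C)(O)/C(CC[C@@H]1OC1(C)C)=C/CCC=C
F4 | step 3 | 1-[(1R,2R,4S)-2-(but-3-en-1-yl)-4-hydroxy-1,3,3-trimethylcyclohexyl]ethan-1-one | C=CCC[C@@H]1C(C)(C)[C@@H](O)CC[C@@]1(C)C(C)=O
F5 | step 3 | O-[(1S,3R,4R)-4-acetyl-3-(but-3-en-1-yl)-2,2,4-trimethylcyclohexyl] 1H-imidazole-1-carbothioate | C=CCC[C@@H]1C(C)(C)[C@@H](OC(=S)n2ccnc2)CC[C@@]1(C)C(C)=O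
F6 | step 10 | (2R)-2-{[(4-methoxyphenyl)methoxy]methyl}oxirane | COc1ccc(COC[C@H]2CO2)cc1
F7 | step 10 | (2S)-2-hydroxy-3-[(4-methoxyphenyl)methoxy]propyl (3R)-3-methyl-6-oxo-6-[(1R,2R)-1,3,3-trimethyl-2-(3-oxobutyl)cyclohexyl]hexanoate | CC(=O)CC[C@@H]1C(C)(C)CCC[C@@]1(C)C(=O)CC[C@@H](C)CC(=O)OC[C@H](COCc2ccc(OC)cc2)O
F8 | step 10 | (2S)-2-acetoxy-3-[(4-methoxyphenyl)methoxy]propyl (3R)-3-methyl-6-oxo-6-[(1R,2R)-1,3,3-trimethyl-2-(3-oxobutyl)cyclohexyl]hexanoate | CC(=O)CC[C@@H]1C(C)(C)CCC[C@@]1(C)C(=O)CC[C@@H](C)CC(=O)OC[C@H](COCc2ccc(OC)cc2)OC(C)=O
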